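**Retrosynthetic overview**
- The acidic 4‑OH is unmasked last from a MOM ether. The diene is cut between its two inner CH carbons: Suzuki coupling of an E‑alkenylboronate (from cross‑metathesis of a terminal vinyl group) with a Z‑trisubstituted vinyl iodide.
- The Z‑vinyl iodide comes from syn‑carbocupration of propyne by the 3‑(furan‑3‑yl)propyl Grignard reagent. The furan ring itself is built by Diels–Alder/retro‑Diels–Alder reaction of 4‑phenyloxazole with 5‑chloropent‑1‑yne (key step, PhCN is lost).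
- The exocyclic enol‑lactone alkene comes from a vinylogous aldol condensation of the C5 anion of MOM‑protected 3‑methyltetronic acid with (2R,6R)‑2,6‑dimethyloct‑7‑enal, then Z→E photoisomerisation before any diene is present.
- The aldehyde comes from SN2 (inversion) coupling of tert‑butyl (R)‑lactate triflate with the Grignard reagent made from (R)‑β‑citronellene; both stereocentres are bought.
- Ring order: the furan is formed first (step 1); the butenolide ring is bought intact and only elaborated at C5.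

Assumption: the SMILES is read literally (5E enol‑lactone alkene with the side chain on the C4–OH side, both methyl‑bearing centres R, diene 7E,9Z in side‑chain locants); 4‑phenyloxazole, (R)‑β‑citronellene, tert‑butyl (R)‑lactate and 3‑methyltetronic acid are taken as purchasable.

**Route**

Step 1
Reactants: 1 5‑chloropent‑1‑yne; 2 4‑phenyloxazole
Product: 4 3‑(3‑chloropropyl)furan, via oxazole–alkyne cycloadduct 3 (not isolated)
Conditions: neat, 1 (3 equiv), sealed tube, 210 °C, 24 h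
Reagents that add atoms: none
Why: Kondrat'eva‑type [4+2] cycloaddition of the oxazole across C2/C5 with the alkyne, then retro‑Diels–Alder loss of benzonitrile, forms the furan ring, and either regioisomeric adduct collapses to the same 3‑substituted furan.

Step 2
Reactants: 4 3‑(3‑chloropropyl)furan; 5 propyne
Product: 8 3‑[(4Z)‑5‑iodo‑4‑methylpent‑4‑en‑1‑yl]furan, via Grignard reagent 6 (not isolated), via alkenylcopper reagent 7 (not isolated)
Conditions: Mg, Et2O, reflux; CuBr·SMe2 (1 equiv), Et2O/Me2S, −45 °C; 5 (3 equiv), −25 °C; I2, THF, −50 → 0 °C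
Reagents that add atoms: iodine (II)
Why: Normant syn‑carbocupration puts the alkyl group on the internal alkyne carbon and copper cis to it, and iodinolysis with retention fixes the Z trisubstituted alkene.

Step 3
Reactants: 9 (3R)‑3,7‑dimethylocta‑1,6‑diene ((R)‑β‑citronellene)
Product: 11 (4R)‑4‑methylhex‑5‑en‑1‑ol, via aldehyde 10 (not isolated)
Conditions: O3 (1.0 equiv), CH2Cl2/MeOH 5:1, −78 °C; then NaBH4, −78 → 20 °C
Reagents that add atoms: ozone ([O-][O+]=O)
Why: Chemoselective ozonolysis cleaves the electron‑rich trisubstituted alkene much faster than the vinyl group and NaBH4 reduces the cleavage products in the same flask; the bought stereocentre is untouched.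

Step 4
Reactants: 11 (4R)‑4‑methylhex‑5‑en‑1‑ol
Product: 12 (3R)‑6‑chloro‑3‑methylhex‑1‑ene
Conditions: PPh3, N‑chlorosuccinimide, CH2Cl2, 0 → 20 °C
Reagents that add atoms: N‑chlorosuccinimide (O=C1CCC(=O)N1Cl)
Why: Appel‑type chlorination of the primary alcohol by SN2 at a carbon remote from the stereocentre.

Step 5
Reactants: 13 tert‑butyl (2R)‑2‑hydroxypropanoate
Product: 14 tert‑butyl (2R)‑2‑{[(trifluoromethyl)sulfonyl]oxy}propanoate
Conditions: Tf2O, 2,6‑lutidine, CH2Cl2, −78 → 0 °C; used at once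
Reagents that add atoms: trifluoromethanesulfonic anhydride (O=S(=O)(OS(=O)(=O)C(F)(F)F)C(F)(F)F)
Why: O‑sulfonylation does not break the C–O bond, so the bought lactate configuration is kept in the activated electrophile.

Step 6
Reactants: 12 (3R)‑6‑chloro‑3‑methylhex‑1‑ene; 14 tert‑butyl (2R)‑2‑{[(trifluoromethyl)sulfonyl]oxy}propanoate
Product: 16 tert‑butyl (2R,6R)‑2,6‑dimethyloct‑7‑enoate, via Grignard reagent 15 (not isolated)
Conditions: 12, Mg (I2‑activated), THF, 25–50 °C; then 14, ZnCl2 (5 mol %), THF, 0 °C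
Reagents that add atoms: none
Why: Zinc‑catalysed sp3–sp3 cross‑coupling of the α‑triflyloxy ester with the alkyl Grignard reagent (via a triorganozincate) is a clean SN2 with inversion, which turns the bought (R)‑lactate centre into the (2R) methyl‑bearing centre.

Step 7
Reactants: 16 tert‑butyl (2R,6R)‑2,6‑dimethyloct‑7‑enoate
Product: 17 (2R,6R)‑2,6‑dimethyloct‑7‑enal
Conditions: i‑Bu2AlH (1.1 equiv), CH2Cl2, −78 °C; MeOH quench; used crude
Reagents that add atoms: none
Why: Partial hydride reduction stops at the tetrahedral aluminium hemiacetal at −78 °C, which releases the aldehyde on work‑up without epimerising the α‑centre.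

Step 8
Reactants: 18 4‑hydroxy‑3‑methylfuran‑2(5H)‑one (3‑methyltetronic acid)
Product: 19 4‑(methoxymethoxy)‑3‑methylfuran‑2(5H)‑one
Conditions: MOMCl, i‑Pr2NEt, CH2Cl2, 0 → 20 °C
Reagents that add atoms: chloromethyl methyl ether (COCCl)
Why: O‑alkylation of the vinylogous acid on its 4‑oxygen by a hard electrophile masks the acidic OH and leaves C5 free for deprotonation.

Step 9
Reactants: 19 4‑(methoxymethoxy)‑3‑methylfuran‑2(5H)‑one; 17 (2R,6R)‑2,6‑dimethyloct‑7‑enal
Product: 23 (5Z)‑5‑[(2R,6R)‑2,6‑dimethyloct‑7‑en‑1‑ylidene]‑4‑(methoxymethoxy)‑3‑methylfuran‑2(5H)‑one, via lithium furanolate 20 (not isolated), via lithium aldolate 21 (not isolated), via aldol mesylate 22 (not isolated)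
Conditions: 19, LiN(i‑Pr)2, THF, −78 °C; 17, −78 °C; MsCl, −78 → 0 °C; DBU, 0 → 20 °C
Reagents that add atoms: none
Why: Vinylogous aldol addition of the C5 anion to the aldehyde followed by mesylation and E1cB elimination gives the thermodynamically preferred Z‑ylidene (chain away from the 4‑alkoxy group); the transient carbinol centres are destroyed and the side‑chain centres are not touched.

Step 10
Reactants: 23 (5Z)‑5‑[(2R,6R)‑2,6‑dimethyloct‑7‑en‑1‑ylidene]‑4‑(methoxymethoxy)‑3‑methylfuran‑2(5H)‑one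
Product: 24 (5E)‑5‑[(2R,6R)‑2,6‑dimethyloct‑7‑en‑1‑ylidene]‑4‑(methoxymethoxy)‑3‑methylfuran‑2(5H)‑one
Conditions: hν (300 nm, Pyrex), degassed MeCN, 20 °C; chromatographic separation, recovered 23 re‑irradiated
Reagents that add atoms: none
Why: Direct photochemical Z/E isomerisation of the ylidenebutenolide chromophore (the only absorber at this stage) gives a photostationary mixture from which the contra‑thermodynamic E isomer is isolated.

Step 11
Reactants: 24 (5E)‑5‑[(2R,6R)‑2,6‑dimethyloct‑7‑en‑1‑ylidene]‑4‑(methoxymethoxy)‑3‑methylfuran‑2(5H)‑one; 25 4,4,5,5‑tetramethyl‑2‑vinyl‑1,3,2‑dioxaborolane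
Product: 26 (5E)‑5‑[(2R,6R,7E)‑2,6‑dimethyl‑8‑(4,4,5,5‑tetramethyl‑1,3,2‑dioxaborolan‑2‑yl)oct‑7‑en‑1‑ylidene]‑4‑(methoxymethoxy)‑3‑methylfuran‑2(5H)‑one
Conditions: 25 (3 equiv), second‑generation Hoveyda–Grubbs catalyst RuCl2(H2IMes)(=CH‑C6H4‑2‑O‑i‑Pr) (5 mol %), CH2Cl2, 40 °C
Reagents that add atoms: none
Why: Olefin cross‑metathesis of the terminal vinyl group with the vinylboronate, driven by ethene loss, gives the E‑alkenylboronate because of the bulky boronate and the allylic branch, while the trisubstituted enol‑lactone alkene is inert to the ruthenium carbene.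

Step 12
Reactants: 26 the E‑alkenylboronate from step 11; 8 3‑[(4Z)‑5‑iodo‑4‑methylpent‑4‑en‑1‑yl]furan
Product: 27 (5E)‑5‑[(2R,6R,7E,9Z)‑13‑(furan‑3‑yl)‑2,6,10‑trimethyltrideca‑7,9‑dien‑1‑ylidene]‑4‑(methoxymethoxy)‑3‑methylfuran‑2(5H)‑one
Conditions: Pd(PPh3)4 (5 mol %), K3PO4 (aq.), THF, 40 °C
Reagents that add atoms: none
Why: Suzuki–Miyaura coupling proceeds with retention at both sp2 carbons and so joins the E‑boronate and the Z‑iodide into the (7E,9Z)‑diene.

Step 13
Reactants: 27 the MOM‑protected tetronate from step 12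
Product: 28 (5E)‑5‑[(2R,6R,7E,9Z)‑13‑(furan‑3‑yl)‑2,6,10‑trimethyltrideca‑7,9‑dien‑1‑ylidene]‑4‑hydroxy‑3‑methylfuran‑2(5H)‑one (target)
Conditions: 2 M HCl, THF, 20 °C
Reagents that add atoms: none
Why: Mild acid hydrolysis of the vinylogous acetal ester frees the tetronic acid without a nucleophile that could add to the ylidene carbon and scramble its geometry.

**Compound list**
1 | 5‑chloropent‑1‑yne | C#CCCCCl | starting material
2 | 4‑phenyloxazole | c1ccc(-c2cocn2)cc1 | starting material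
3 | 5‑(3‑chloropropyl)‑3‑phenyl‑7‑oxa‑2‑azabicyclo[2.2.1]hepta‑2,5‑diene (either regioisomer) | ClCCCC1=CC2N=C(c3ccccc3)C1O2 | intermediate
4 | 3‑(3‑chloropropyl)furan | ClCCCc1ccoc1 | intermediate
5 | propyne | CC#C | starting material
6 | [3‑(furan‑3‑yl)propyl]magnesium chloride | Cl[Mg]CCCc1ccoc1 | intermediate
7 | (Z)‑[5‑(furan‑3‑yl)‑2‑methylpent‑1‑en‑1‑yl]copper (MgBrCl complex) | [Cu]/C=C(/C)CCCc1ccoc1 | intermediate
8 | 3‑[(4Z)‑5‑iodo‑4‑methylpent‑4‑en‑1‑yl]furan | I/C=C(/C)CCCc1ccoc1 | intermediate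
9 | (3R)‑3,7‑dimethylocta‑1,6‑diene | C=C[C@H](C)CCC=C(C)C | starting material
10 | (4R)‑4‑methylhex‑5‑enal | C=C[C@H](C)CCC=O | intermediate
11 | (4R)‑4‑methylhex‑5‑en‑1‑ol | C=C[C@H](C)CCCO | intermediate
12 | (3R)‑6‑chloro‑3‑methylhex‑1‑ene | C=C[C@H](C)CCCCl | intermediate
13 | tert‑butyl (2R)‑2‑hydroxypropanoate | C[C@@H](O)C(=O)OC(C)(C)C | starting material
14 | tert‑butyl (2R)‑2‑{[(trifluoromethyl)sulfonyl]oxy}propanoate | C[C@@H](OS(=O)(=O)C(F)(F)F)C(=O)OC(C)(C)C | intermediate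
15 | [(4R)‑4‑methylhex‑5‑en‑1‑yl]magnesium chloride | C=C[C@H](C)CCC[Mg]Cl | intermediate
16 | tert‑butyl (2R,6R)‑2,6‑dimethyloct‑7‑enoate | C=C[C@H](C)CCC[C@@H](C)C(=O)OC(C)(C)C | intermediate
17 | (2R,6R)‑2,6‑dimethyloct‑7‑enal | C=C[C@H](C)CCC[C@@H](C)C=O | intermediate
18 | 4‑hydroxy‑3‑methylfuran‑2(5H)‑one | CC1=C(O)COC1=O | starting material
19 | 4‑(methoxymethoxy)‑3‑methylfuran‑2(5H)‑one | CC1=C(OCOC)COC1=O | intermediate
20 | lithium 4‑(methoxymethoxy)‑3‑methylfuran‑2‑olate | [Li+].[O-]c1occ(OCOC)c1C | intermediate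
21 | lithium alkoxide of 5‑[(2R,6R)‑1‑hydroxy‑2,6‑dimethyloct‑7‑en‑1‑yl]‑4‑(methoxymethoxy)‑3‑methylfuran‑2(5H)‑one (mixture at C5 and C1') | [Li+].[O-]C([C@H](C)CCC[C@@H](C)C=C)C1OC(=O)C(C)=C1OCOC | intermediate
22 | (2R,6R)‑1‑[3‑(methoxymethoxy)‑4‑methyl‑5‑oxo‑2,5‑dihydrofuran‑2‑yl]‑2,6‑dimethyloct‑7‑en‑1‑yl methanesulfonate (mixture at C5 and C1') | CS(=O)(=O)OC([C@H](C)CCC[C@@H](C)C=C)C1OC(=O)C(C)=C1OCOC | intermediate
23 | (5Z)‑5‑[(2R,6R)‑2,6‑dimethyloct‑7‑en‑1‑ylidene]‑4‑(methoxymethoxy)‑3‑methylfuran‑2(5H)‑one | CC1=C(OCOC)/C(=C/[C@H](C)CCC[C@@H](C)C=C)OC1=O | intermediate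
24 | (5E)‑5‑[(2R,6R)‑2,6‑dimethyloct‑7‑en‑1‑ylidene]‑4‑(methoxymethoxy)‑3‑methylfuran‑2(5H)‑one | CC1=C(OCOC)/C(=C\[C@H](C)CCC[C@@H](C)C=C)OC1=O | intermediate
25 | 4,4,5,5‑tetramethyl‑2‑vinyl‑1,3,2‑dioxaborolane | C=CB1OC(C)(C)C(C)(C)O1 | starting material
26 | (5E)‑5‑[(2R,6R,7E)‑2,6‑dimethyl‑8‑(4,4,5,5‑tetramethyl‑1,3,2‑dioxaborolan‑2‑yl)oct‑7‑en‑1‑ylidene]‑4‑(methoxymethoxy)‑3‑methylfuran‑2(5H)‑one | CC1=C(OCOC)/C(=C\[C@H](C)CCC[C@@H](C)/C=C/B2OC(C)(C)C(C)(C)O2)OC1=O | intermediate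
27 | (5E)‑5‑[(2R,6R,7E,9Z)‑13‑(furan‑3‑yl)‑2,6,10‑trimethyltrideca‑7,9‑dien‑1‑ylidene]‑4‑(methoxymethoxy)‑3‑methylfuran‑2(5H)‑one | CC1=C(OCOC)/C(=C\[C@H](C)CCC[C@@H](C)/C=C/C=C(/C)CCCc2ccoc2)OC1=O | intermediate
28 | (5E)‑5‑[(2R,6R,7E,9Z)‑13‑(furan‑3‑yl)‑2,6,10‑trimethyltrideca‑7,9‑dien‑1‑ylidene]‑4‑hydroxy‑3‑methylfuran‑2(5H)‑one | CC1=C(O)/C(=C\[C@H](C)CCC[C@@H](C)/C=C/C=C(/C)CCCc2ccoc2)OC1=O | target

**Step count and risks**

Total: 13 steps. Longest linear sequence: 9 steps (steps 3, 4, 6, 7, 9, 10, 11, 12, 13, starting from 9).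

The least secure operation is step 10. The E‑ylidene is the strained isomer, the photostationary ratio is not known in advance, and the E compound must then survive steps 11 to 13. The fallback sets the geometry by a stereospecific elimination instead of by light and sets out from 19 and 17. Silylation of 19 (Me3SiOTf, Et3N, CH2Cl2, 0 °C) gives 4‑(methoxymethoxy)‑3‑methyl‑2‑[(trimethylsilyl)oxy]furan F4. Its fluoride‑promoted vinylogous Mukaiyama aldol addition to 17 (Bu4NF, THF, −78 °C), with chromatographic removal of the threo isomers, gives the erythro adduct (5R)‑5‑[(1R,2R,6R)‑1‑hydroxy‑2,6‑dimethyloct‑7‑en‑1‑yl]‑4‑(methoxymethoxy)‑3‑methylfuran‑2(5H)‑one F5; its 5S,1'S erythro companion is carried along and behaves alike. Anti‑periplanar dehydration under Mitsunobu conditions (PPh3, diethyl azodicarboxylate, THF) turns the erythro adducts stereospecifically into the E‑alkene, and the route is rejoined at 24.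

The second risk is step 1. The alkyne is unactivated, the temperature is high, and the alkyl chloride may alkylate the oxazole nitrogen, so conversion can be poor. The fallback buys the furan ring instead of building it; it drops 1 and 2 and sets out from purchased 3‑bromofuran F1. Bromine–lithium exchange (n‑BuLi, THF, −78 °C) gives furan‑3‑yllithium F2, which opens oxetane in the presence of BF3·OEt2 to give 3‑(furan‑3‑yl)propan‑1‑ol F3. PPh3/N‑chlorosuccinimide converts this into the chloride, and the route is rejoined at 4.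

The third risk is step 12. The aqueous base may hydrolyse the enol lactone or let the E‑ylidene drift to Z. The fallback is base‑free, replaces the cross‑coupling by a metathesis and sets out from 8 and 24. Stille coupling of 8 with tributyl(vinyl)stannane (Pd(PPh3)4, DMF, 40 °C) gives 3‑[(4Z)‑4‑methylhepta‑4,6‑dien‑1‑yl]furan F6 with retention. Cross‑metathesis of its terminal vinyl group with the vinyl group of 24 (second‑generation Hoveyda–Grubbs catalyst RuCl2(H2IMes)(=CH‑C6H4‑2‑O‑i‑Pr), CH2Cl2, 40 °C) forms the E‑disubstituted alkene and leaves the trisubstituted Z‑alkene alone. The route is rejoined at 27, and 26 is not needed.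

**Further compounds**
F1 | step 1 | 3‑bromofuran | Brc1ccoc1
F2 | step 1 | furan‑3‑yllithium | [Li]c1ccoc1
F3 | step 1 | 3‑(furan‑3‑yl)propan‑1‑ol | OCCCc1ccoc1
F4 | step 10 | 4‑(methoxymethoxy)‑3‑methyl‑2‑[(trimethylsilyl)oxy]furan | COCOc1coc(O[Si](C)(C)C)c1C
F5 | step 10 | (5R)‑5‑[(1R,2R,6R)‑1‑hydroxy‑2,6‑dimethyloct‑7‑en‑1‑yl]‑4‑(methoxymethoxy)‑3‑methylfuran‑2(5H)‑one | O[C@H]([C@H](C)CCC[C@@H](C)C=C)[C@H]1OC(=O)C(C)=C1OCOC
F6 | step 12 | 3‑[(4Z)‑4‑methylhepta‑4,6‑dien‑1‑yl]furan | C=C/C=C(/C)CCCc1ccoc1
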